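The bond between C18, the tetrahydrofuran carbon flanked by O17 and C3, and C10, the carbon that finally bears the methyl group and O9, is disconnected. The key step closes the nine-membered oxonane ring on this bond: SmI2 turns a 2-pyridyl sulfone at C18 into a configurationally labile anomeric organosamarium, which adds to a C10 aldehyde at the end of the C16 side chain. It exploits the cis relation of C16 and C18 across the tetrahydrofuran ring, so both sulfone anomers funnel into one bridged bicycle. The precursor is a cis-fused tetrahydrofuran–cyclohexane from an auxiliary-controlled Diels–Alder reaction; oxidation, methyl addition and etherification onto C8 then finish the oxepane.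

Key step: step 21

Remark: atom labels follow the target SMILES from left to right: C1 (CH–OAc), C2, C3, C4, C5, C6 (CH–CH3), C7 (CH–CH3), C8, O9, C10, C11–C13, C14 (C=O), C15, C16, O17, C18. "Target configuration" means the arrangement in space found in the target (1R,2R,3S,4S,6R,7R,10S,16S,18S in these labels).
Remark: TBDPS = tert-butyldiphenylsilyl, TBS = tert-butyldimethylsilyl, TES = triethylsilyl; compounds 1, 2, 4, 8, 9 and 13 are taken as commercial.

Step 1
Reactants: 1 (R)-4-benzyl-1,3-oxazolidin-2-one; 2 (diethoxyphosphoryl)acetic acid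
Product: 3 (R)-4-benzyl-3-[(diethoxyphosphoryl)acetyl]-1,3-oxazolidin-2-one
Conditions: t-BuCOCl, Et3N, THF, −20 °C; then 1, LiCl, rt
Reagents that add atoms: none
Why: N-acylation of the oxazolidinone through the mixed pivalic anhydride should give the phosphonate imide for the later olefination; no stereocentre is formed.

Step 2
Reactants: 4 methyl (S)-3-hydroxy-2-methylpropanoate
Product: 5 methyl (S)-3-(TBDPS-oxy)-2-methylpropanoate
Conditions: t-BuPh2SiCl, imidazole, DMF, rt
Reagents that add atoms: tert-butyl(chloro)diphenylsilane, CC(C)(C)[Si](Cl)(c1ccccc1)c1ccccc1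
Why: Silylation of the primary alcohol gives an ether that should survive Lewis acid, acidic methanol and hydride steps; the C7 stereocentre is untouched.

Step 3
Reactants: 5 methyl (S)-3-(TBDPS-oxy)-2-methylpropanoate
Product: 6 (S)-3-(TBDPS-oxy)-2-methylpropanal
Conditions: i-Bu2AlH (1.05 equiv), CH2Cl2, −78 °C; aqueous potassium sodium tartrate
Reagents that add atoms: none
Why: Partial ester reduction at −78 °C stops at the tetrahedral aluminate, so the aldehyde should form without loss of the α-stereocentre.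

Step 4
Reactants: 6 (S)-3-(TBDPS-oxy)-2-methylpropanal; 3 (R)-4-benzyl-3-[(diethoxyphosphoryl)acetyl]-1,3-oxazolidin-2-one
Product: 7 (R)-4-benzyl-3-[(2E,4R)-5-(TBDPS-oxy)-4-methylpent-2-enoyl]-1,3-oxazolidin-2-one
Conditions: LiCl, i-Pr2NEt, MeCN, rt
Reagents that add atoms: none
Why: The Horner–Wadsworth–Emmons reaction under LiCl/amine conditions is E-selective and mild enough to keep the α-stereocentre of the aldehyde.

Step 5
Reactants: 8 methacrolein; 9 ethyl (triphenylphosphoranylidene)acetate
Product: 10 ethyl (2E)-4-methylpenta-2,4-dienoate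
Conditions: CH2Cl2, rt
Reagents that add atoms: none
Why: The Wittig reaction of a stabilised ylide should give the E-dienoate.

Step 6
Reactants: 10 ethyl (2E)-4-methylpenta-2,4-dienoate
Product: 11 (2E)-4-methylpenta-2,4-dien-1-ol
Conditions: i-Bu2AlH (2.2 equiv), CH2Cl2, −78 °C
Reagents that add atoms: none
Why: 1,2-Reduction of the conjugated ester gives the dienol without touching the diene.

Step 7
Reactants: 11 (2E)-4-methylpenta-2,4-dien-1-ol
Product: 12 triethyl{[(2E)-4-methylpenta-2,4-dien-1-yl]oxy}silane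
Conditions: Et3SiCl, imidazole, CH2Cl2, 0 °C
Reagents that add atoms: chlorotriethylsilane, CC[Si](Cl)(CC)CC
Why: The TES ether masks the alcohol during the Lewis acid cycloaddition and can later be oxidised directly.

Step 8
Reactants: 13 hept-6-en-2-one
Product: 14 (hepta-1,6-dien-2-yloxy)trimethylsilane
Conditions: LiN(i-Pr)2, THF, −78 °C; then Me3SiCl
Reagents that add atoms: chlorotrimethylsilane, C[Si](C)(C)Cl
Why: Kinetic deprotonation at the methyl group and O-silylation give the terminal silyl enol ether that will deliver C15–C10.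

Step 9
Reactants: 7 (R)-4-benzyl-3-[(2E,4R)-5-(TBDPS-oxy)-4-methylpent-2-enoyl]-1,3-oxazolidin-2-one; 12 triethyl{[(2E)-4-methylpenta-2,4-dien-1-yl]oxy}silane
Product: 15 Diels–Alder adduct (N-acyl oxazolidinone of the trisubstituted cyclohexenecarboxylic acid)
Conditions: Et2AlCl (1.5 equiv), 12 (3 equiv), CH2Cl2, −78 → −20 °C
Reagents that add atoms: none
Why: In this Diels–Alder reaction of the Et2AlCl-chelated s-cis imide the diene should add opposite the benzyl group, setting C3 and C4 trans from the E-alkene, while the endo transition state places the C16 arm cis to the acyl carbon C18 (C2) and the 1-alkyl and 3-methyl groups of the diene both direct the required regiochemistry.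

Step 10
Reactants: 15 Diels–Alder adduct
Product: 16 aldehyde imide (C16 aldehyde)
Conditions: (COCl)2, DMSO, CH2Cl2, −78 → −40 °C; then i-Pr2NEt, −78 °C, cold work-up
Reagents that add atoms: none
Why: Swern oxidation acts directly on the primary TES ether and should leave the TBDPS ether untouched; low temperature protects the β,γ-unsaturated aldehyde.

Step 11
Reactants: 16 aldehyde imide
Product: 18 cis-fused methoxy lactone, via hemiacetal imide 17 (not isolated)
Conditions: MeOH, camphorsulfonic acid (cat.), CH2Cl2, 0 °C → rt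
Reagents that add atoms: methanol, CO
Why: The hemiacetal hydroxyl, held cis to the activated imide, should acylate itself (5-exo-trig acyl transfer) and release the auxiliary, which drains the acetal equilibrium; C16 forms as both epimers, and this centre is reset in step 16.

Step 12
Reactants: 18 cis-fused methoxy lactone
Product: 19 C1 alcohol (hydroxyl trans to C16)
Conditions: BH3·SMe2, THF, 0 °C; then NaBO3·4H2O, H2O, rt
Reagents that add atoms: sodium perborate, [Na+].[O-]OB=O
Why: Hydroboration–oxidation adds H and B syn from the convex face of the cis-fused bicycle, with boron on the less substituted C1, so the C6 methyl should end cis to C16 as in the target and the C1 hydroxyl on the wrong face for later inversion.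

Step 13
Reactants: 19 C1 alcohol (hydroxyl trans to C16)
Product: 20 C1 ketone
Conditions: Dess–Martin periodinane, NaHCO3, CH2Cl2, 0 °C
Reagents that add atoms: none
Why: Buffered Dess–Martin oxidation gives the ketone under non-enolising conditions, so the C6 centre should be kept.

Step 14
Reactants: 20 C1 ketone
Product: 21 C1 alcohol (target configuration)
Conditions: NaBH4, MeOH/CH2Cl2, −78 → −40 °C
Reagents that add atoms: none
Why: In this borohydride reduction hydride should again arrive from the convex face, opposite the C6 methyl and the C16 carbon, giving the C1 alcohol cis to both.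

Step 15
Reactants: 21 C1 alcohol (target configuration)
Product: 22 C1 TBS ether
Conditions: t-BuMe2SiOTf, 2,6-lutidine, CH2Cl2, −40 → 0 °C
Reagents that add atoms: tert-butyldimethylsilyl trifluoromethanesulfonate, CC(C)(C)[Si](C)(C)OS(=O)(=O)C(F)(F)F
Why: Silyl triflate silylation protects the hindered secondary alcohol against the hydride, organometallic and oxidation steps that follow.

Step 16
Reactants: 22 C1 TBS ether; 14 (hepta-1,6-dien-2-yloxy)trimethylsilane
Product: 24 dimethyl ketal lactone, via keto lactone 23 (not isolated)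
Conditions: Me3SiOTf (1.1 equiv), CH2Cl2, −78 °C; then Me3SiOMe (3 equiv), −78 → −30 °C
Reagents that add atoms: methoxytrimethylsilane, CO[Si](C)(C)C
Why: Mukaiyama-type addition of the silyl enol ether to the oxocarbenium ion from the C16 methoxy acetal should occur on the convex face, anti to the C2–C1 bond, setting C16 in the target configuration; the new C14 ketone is masked in the same flask by silyl triflate ketalisation.

Step 17
Reactants: 24 dimethyl ketal lactone
Product: 25 lactol (C18 hemiacetal)
Conditions: i-Bu2AlH, CH2Cl2, −78 °C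
Reagents that add atoms: none
Why: Partial reduction of the γ-lactone stops at the lactol; ketal, alkene and silyl ethers are inert.

Step 18
Reactants: 25 lactol (C18 hemiacetal)
Product: 26 2-pyridylthio acetal
Conditions: 2,2′-dipyridyl disulfide, Bu3P, CH2Cl2, rt
Reagents that add atoms: 2,2′-dipyridyl disulfide, c1ccc(SSc2ccccn2)nc1
Why: The phosphine–disulfide redox condensation replaces the hemiacetal hydroxyl by the pyridylthio group under neutral conditions that spare the dimethyl ketal; the C18 configuration is irrelevant.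

Step 19
Reactants: 26 2-pyridylthio acetal
Product: 27 2-pyridyl sulfone
Conditions: 3-ClC6H4CO3H (2.2 equiv), NaHCO3, CH2Cl2, −20 → 0 °C
Reagents that add atoms: 3-chloroperbenzoic acid, OOC(=O)c1cccc(Cl)c1
Why: Peracid oxidation of sulfide to sulfone is much faster than epoxidation of the monosubstituted alkene.

Step 20
Reactants: 27 2-pyridyl sulfone
Product: 28 sulfone aldehyde (C10 aldehyde)
Conditions: O3, pyridine, CH2Cl2, −78 °C; then PPh3
Reagents that add atoms: ozone, [O-][O+]=O
Why: Ozonolysis with reductive work-up cleaves the only alkene and gives the C10 aldehyde.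

Step 21
Reactants: 28 sulfone aldehyde (C10 aldehyde)
Product: 30 oxonane carbinol, via anomeric organosamarium 29 (not isolated)
Conditions: SmI2 (3 equiv), THF, rt, slow addition of 28 (final 0.002 M)
Reagents that add atoms: none
Why: In this samarium Barbier reaction SmI2 reduces the 2-pyridyl sulfone to a 2-tetrahydrofuranyl radical stabilised by O17, and a second electron gives a trivalent organosamarium that adds to the C10 aldehyde and forms the C18–C10 bond. The closest known reaction is the intermolecular samarium Barbier C-glycosylation of glycosyl 2-pyridyl sulfones with aldehydes and ketones, which runs without hexamethylphosphoramide and so leaves the aldehyde unreduced. The nine-membered oxonane closes in the 9-exo-trig mode, the carbonyl oxygen staying outside the ring. C18 is set by the tether: the chain is anchored on C16, so the bond can only form on the tetrahydrofuran face cis to C16, and because radical and organosamarium invert freely both sulfone anomers converge on this configuration; the C10 carbinol forms as a mixture that step 22 erases. The step needs reduction of the sulfone before the aldehyde (pyridyl sulfone, no additive), no attack on C14 (dimethyl ketal, whose geminal substitution also favours folding) and ring closure over intermolecular coupling (slow addition, high dilution).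

Step 22
Reactants: 30 oxonane carbinol
Product: 31 C10 ketone
Conditions: Dess–Martin periodinane, NaHCO3, CH2Cl2, rt
Reagents that add atoms: none
Why: Dess–Martin oxidation turns the carbinol mixture into a single α-alkoxy ketone.

Step 23
Reactants: 31 C10 ketone
Product: 32 tertiary alcohol (C10 target configuration)
Conditions: MeMgCl (2 equiv), THF, −78 °C
Reagents that add atoms: methylmagnesium chloride, C[Mg]Cl
Why: Under polar Felkin–Anh control the Grignard reagent should attack anti to the C18–O17 bond from the outer face of the nine-membered ring, giving the target configuration at C10; the competing chelate would need O17 and C11 antiperiplanar, which the ring does not allow.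

Step 24
Reactants: 32 tertiary alcohol (C10 target configuration)
Product: 33 triol
Conditions: Bu4NF, THF, rt → 45 °C
Reagents that add atoms: none
Why: Fluoride cleaves both silyl ethers and leaves the ketal and the tertiary alcohol.

Step 25
Reactants: 33 triol
Product: 35 oxepane alcohol, via primary triflate 34 (not isolated)
Conditions: (CF3SO2)2O (1.1 equiv), 2,6-lutidine, CH2Cl2, −78 → 0 °C
Reagents that add atoms: none
Why: The primary C8 hydroxyl should be triflated first and displaced by the tertiary C10 hydroxyl (Williamson-type, 7-exo-tet), closing the oxepane without touching a stereocentre.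

Step 26
Reactants: 35 oxepane alcohol
Product: 37 target acetate CNP0288436.2, via acetate dimethyl ketal 36 (not isolated)
Conditions: Ac2O, 4-(dimethylamino)pyridine, pyridine, rt; then 1 M HCl, THF, rt
Reagents that add atoms: acetic anhydride, CC(=O)OC(C)=O; water, O
Why: Acylation of the remaining secondary C1 hydroxyl followed by mild acid hydrolysis of the dimethyl ketal should release the C14 ketone and give the target.

Compound list

1 | (R)-4-benzyl-1,3-oxazolidin-2-one | O=C1N[C@H](Cc2ccccc2)CO1 | starting material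
2 | (diethoxyphosphoryl)acetic acid | CCOP(=O)(CC(=O)O)OCC | starting material
3 | (R)-4-benzyl-3-[(diethoxyphosphoryl)acetyl]-1,3-oxazolidin-2-one | CCOP(=O)(CC(=O)N1[C@H](Cc2ccccc2)COC1=O)OCC | intermediate
4 | methyl (S)-3-hydroxy-2-methylpropanoate | COC(=O)[C@@H](C)CO | starting material
5 | methyl (S)-3-(TBDPS-oxy)-2-methylpropanoate | COC(=O)[C@@H](C)CO[Si](c1ccccc1)(c1ccccc1)C(C)(C)C | intermediate
6 | (S)-3-(TBDPS-oxy)-2-methylpropanal | O=C[C@@H](C)CO[Si](c1ccccc1)(c1ccccc1)C(C)(C)C | intermediate
7 | (R)-4-benzyl-3-[(2E,4R)-5-(TBDPS-oxy)-4-methylpent-2-enoyl]-1,3-oxazolidin-2-one | O=C(/C=C/[C@@H](C)CO[Si](c1ccccc1)(c1ccccc1)C(C)(C)C)N1[C@H](Cc2ccccc2)COC1=O | intermediate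
8 | methacrolein (2-methylprop-2-enal) | CC(=C)C=O | starting material
9 | ethyl (triphenylphosphoranylidene)acetate | CCOC(=O)C=P(c1ccccc1)(c1ccccc1)c1ccccc1 | starting material
10 | ethyl (2E)-4-methylpenta-2,4-dienoate | CCOC(=O)/C=C/C(C)=C | intermediate
11 | (2E)-4-methylpenta-2,4-dien-1-ol | OC/C=C/C(C)=C | intermediate
12 | triethyl{[(2E)-4-methylpenta-2,4-dien-1-yl]oxy}silane | CC[Si](CC)(CC)OC/C=C/C(C)=C | intermediate
13 | hept-6-en-2-one | CC(=O)CCCC=C | starting material
14 | (hepta-1,6-dien-2-yloxy)trimethylsilane | C=C(CCCC=C)O[Si](C)(C)C | intermediate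
15 | (R)-4-benzyl-3-{[(1S,2R,6S)-6-[(2R)-1-(TBDPS-oxy)propan-2-yl]-4-methyl-2-[(TES-oxy)methyl]cyclohex-3-en-1-yl]carbonyl}-1,3-oxazolidin-2-one | C1=C(C)C[C@@H]([C@@H](C)CO[Si](c2ccccc2)(c2ccccc2)C(C)(C)C)[C@H](C(=O)N2[C@H](Cc3ccccc3)COC2=O)[C@@H]1CO[Si](CC)(CC)CC | intermediate
16 | (R)-4-benzyl-3-{[(1S,2R,6S)-6-[(2R)-1-(TBDPS-oxy)propan-2-yl]-2-formyl-4-methylcyclohex-3-en-1-yl]carbonyl}-1,3-oxazolidin-2-one | C1=C(C)C[C@@H]([C@@H](C)CO[Si](c2ccccc2)(c2ccccc2)C(C)(C)C)[C@H](C(=O)N2[C@H](Cc3ccccc3)COC2=O)[C@@H]1C=O | intermediate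
17 | hemiacetal imide: as 16 with CH(OH)OCH3 in place of CHO (both epimers) | C1=C(C)C[C@@H]([C@@H](C)CO[Si](c2ccccc2)(c2ccccc2)C(C)(C)C)[C@H](C(=O)N2[C@H](Cc3ccccc3)COC2=O)[C@@H]1C(O)OC | intermediate
18 | cis-fused methoxy lactone: 3-methoxy-5-methyl-7-[(2R)-1-(TBDPS-oxy)propan-2-yl]-3a,6,7,7a-tetrahydro-2-benzofuran-1(3H)-one; C2, C3, C4 in target configuration, C16 as both epimers | C1=C(C)C[C@@H]([C@@H](C)CO[Si](c3ccccc3)(c3ccccc3)C(C)(C)C)[C@@H]2C(=O)OC(OC)[C@H]12 | intermediate
19 | C1 alcohol of 18 skeleton (alkene hydrated): OH on C1 trans to C16, CH3 on C6 cis to C16 | O[C@H]1[C@H](C)C[C@@H]([C@@H](C)CO[Si](c3ccccc3)(c3ccccc3)C(C)(C)C)[C@@H]2C(=O)OC(OC)[C@H]12 | intermediate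
20 | C1 ketone, C6 methyl cis to C16 | O=C1[C@H](C)C[C@@H]([C@@H](C)CO[Si](c3ccccc3)(c3ccccc3)C(C)(C)C)[C@@H]2C(=O)OC(OC)[C@H]12 | intermediate
21 | C1 alcohol, OH cis to C16 and to the C6 methyl (target configuration at C1–C4, C6, C7) | O[C@@H]1[C@H](C)C[C@@H]([C@@H](C)CO[Si](c3ccccc3)(c3ccccc3)C(C)(C)C)[C@@H]2C(=O)OC(OC)[C@H]12 | intermediate
22 | C1 TBS ether of 21 | CC(C)(C)[Si](C)(C)O[C@@H]1[C@H](C)C[C@@H]([C@@H](C)CO[Si](c3ccccc3)(c3ccccc3)C(C)(C)C)[C@@H]2C(=O)OC(OC)[C@H]12 | intermediate
23 | keto lactone: C16 carries CH2C(=O)(CH2)3CH=CH2 trans to C1 (C16 target configuration) | CC(C)(C)[Si](C)(C)O[C@@H]1[C@H](C)C[C@@H]([C@@H](C)CO[Si](c3ccccc3)(c3ccccc3)C(C)(C)C)[C@@H]2C(=O)O[C@@H](CC(=O)CCCC=C)[C@H]12 | intermediate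
24 | dimethyl ketal lactone: as 23 with C14 as C(OCH3)2 | CC(C)(C)[Si](C)(C)O[C@@H]1[C@H](C)C[C@@H]([C@@H](C)CO[Si](c3ccccc3)(c3ccccc3)C(C)(C)C)[C@@H]2C(=O)O[C@@H](CC(OC)(OC)CCCC=C)[C@H]12 | intermediate
25 | lactol: as 24 with C18 as CH(OH) (both epimers) | CC(C)(C)[Si](C)(C)O[C@@H]1[C@H](C)C[C@@H]([C@@H](C)CO[Si](c3ccccc3)(c3ccccc3)C(C)(C)C)[C@@H]2C(O)O[C@@H](CC(OC)(OC)CCCC=C)[C@H]12 | intermediate
26 | 2-pyridylthio acetal at C18 (both epimers) | CC(C)(C)[Si](C)(C)O[C@@H]1[C@H](C)C[C@@H]([C@@H](C)CO[Si](c3ccccc3)(c3ccccc3)C(C)(C)C)[C@@H]2C(Sc4ccccn4)O[C@@H](CC(OC)(OC)CCCC=C)[C@H]12 | intermediate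
27 | 2-pyridyl sulfone at C18 (both epimers) | CC(C)(C)[Si](C)(C)O[C@@H]1[C@H](C)C[C@@H]([C@@H](C)CO[Si](c3ccccc3)(c3ccccc3)C(C)(C)C)[C@@H]2C(S(=O)(=O)c4ccccn4)O[C@@H](CC(OC)(OC)CCCC=C)[C@H]12 | intermediate
28 | sulfone aldehyde: as 27 with the chain ending in the C10 aldehyde | CC(C)(C)[Si](C)(C)O[C@@H]1[C@H](C)C[C@@H]([C@@H](C)CO[Si](c3ccccc3)(c3ccccc3)C(C)(C)C)[C@@H]2C(S(=O)(=O)c4ccccn4)O[C@@H](CC(OC)(OC)CCCC=O)[C@H]12 | intermediate
29 | anomeric organosamarium: as 28 with SmI2 on C18 in place of the sulfonyl group | CC(C)(C)[Si](C)(C)O[C@@H]1[C@H](C)C[C@@H]([C@@H](C)CO[Si](c3ccccc3)(c3ccccc3)C(C)(C)C)[C@@H]2C([Sm](I)I)O[C@@H](CC(OC)(OC)CCCC=O)[C@H]12 | intermediate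
30 | oxonane carbinol: C18–C10 bond closed, C18 in target configuration, C10 CH(OH) as both epimers, C14 dimethyl ketal | CC(C)(C)[Si](C)(C)O[C@@H]1[C@H](C)C[C@@H]([C@@H](C)CO[Si](c3ccccc3)(c3ccccc3)C(C)(C)C)[C@@H]2[C@@H]4O[C@@H](CC(OC)(OC)CCCC4O)[C@H]12 | intermediate
31 | C10 ketone of 30 | CC(C)(C)[Si](C)(C)O[C@@H]1[C@H](C)C[C@@H]([C@@H](C)CO[Si](c3ccccc3)(c3ccccc3)C(C)(C)C)[C@@H]2[C@@H]4O[C@@H](CC(OC)(OC)CCCC4=O)[C@H]12 | intermediate
32 | tertiary alcohol: C10 bears CH3 and OH in target configuration | CC(C)(C)[Si](C)(C)O[C@@H]1[C@H](C)C[C@@H]([C@@H](C)CO[Si](c3ccccc3)(c3ccccc3)C(C)(C)C)[C@@H]2[C@@H]4O[C@@H](CC(OC)(OC)CCC[C@]4(C)O)[C@H]12 | intermediate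
33 | triol: 32 without both silyl groups (free C1, C8 and C10 hydroxyls) | O[C@@H]1[C@H](C)C[C@@H]([C@@H](C)CO)[C@@H]2[C@@H]4O[C@@H](CC(OC)(OC)CCC[C@]4(C)O)[C@H]12 | intermediate
34 | primary triflate of 33 at C8 | O[C@@H]1[C@H](C)C[C@@H]([C@@H](C)COS(=O)(=O)C(F)(F)F)[C@@H]2[C@@H]4O[C@@H](CC(OC)(OC)CCC[C@]4(C)O)[C@H]12 | intermediate
35 | oxepane alcohol: target skeleton with free C1 hydroxyl and C14 as dimethyl ketal | O[C@H]1[C@@H]2[C@@H]3[C@@H](C[C@H]1C)[C@@H](C)CO[C@@]1(C)CCCC(OC)(OC)C[C@@H]2O[C@@H]31 | intermediate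
36 | acetate dimethyl ketal: target with C14 as dimethyl ketal | CC(=O)O[C@H]1[C@@H]2[C@@H]3[C@@H](C[C@H]1C)[C@@H](C)CO[C@@]1(C)CCCC(OC)(OC)C[C@@H]2O[C@@H]31 | intermediate
37 | CNP0288436.2: tetracyclic C1 acetate with C14 ketone, (1R,2R,3S,4S,6R,7R,10S,16S,18S) in the labels of the remark | CC(=O)O[C@H]1[C@@H]2[C@@H]3[C@@H](C[C@H]1C)[C@@H](C)CO[C@@]1(C)CCCC(=O)C[C@@H]2O[C@@H]31 | target

Total step count: 26. Longest linear sequence: 21 steps (from 4 through steps 2–4 and 9–26).

Steps most likely to fail

1. Step 21. Protonation of the anomeric organosamarium or intermolecular carbonyl coupling may outrun the slow nine-membered closure. The fallback sets out from 26 and comes back at 30. Reductive lithiation of the pyridylthio acetal with lithium 4,4′-di-tert-butylbiphenylide at −78 °C and trapping with Bu3SnCl should give the anomeric tributylstannane F1. Cleavage of its terminal alkene with OsO4 (catalytic), NaIO4 and 2,6-lutidine should give the stannyl aldehyde F2. Tin–lithium exchange with n-BuLi at −78 °C under high dilution then gives an α-alkoxy organolithium that adds to the aldehyde in a fast polar step and delivers 30.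

2. Step 10. The ring double bond may migrate into conjugation with the new aldehyde, with loss of configuration at C2, during oxidation or handling. The fallback sets out from 8 (with 7) and comes back at 18, and never handles the free β,γ-unsaturated aldehyde. Wittig reaction of 8 with (triphenylphosphoranylidene)acetaldehyde should give (2E)-4-methylpenta-2,4-dienal F3. Propane-1,3-dithiol and BF3·OEt2 convert it into the dithiane diene F4. The same Et2AlCl-promoted Diels–Alder reaction with 7 gives the dithianyl adduct F5, and LiOH/H2O2 removes the auxiliary to give the dithianyl acid F6. Oxidative dithiane cleavage with PhI(OCOCF3)2 in MeOH, the neighbouring acid capturing the oxocarbenium ion, gives 18.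

3. Step 13. The C6 methyl next to the new ketone may epimerise by enolisation before the reduction. The fallback sets out from 19 and comes back at 21 without passing through a ketone. Mitsunobu inversion with 4-nitrobenzoic acid, PPh3 and diisopropyl azodicarboxylate should give the inverted 4-nitrobenzoate F7, and methanolysis with NaN3 in MeOH gives 21.

Further compounds
F1 | step 21 | anomeric tributylstannane (26 with SnBu3 on C18 in place of the pyridylthio group) | CC(C)(C)[Si](C)(C)O[C@@H]1[C@H](C)C[C@@H]([C@@H](C)CO[Si](c3ccccc3)(c3ccccc3)C(C)(C)C)[C@@H]2C([Sn](CCCC)(CCCC)CCCC)O[C@@H](CC(OC)(OC)CCCC=C)[C@H]12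
F2 | step 21 | stannyl aldehyde (F1 with the chain ending in the C10 aldehyde) | CC(C)(C)[Si](C)(C)O[C@@H]1[C@H](C)C[C@@H]([C@@H](C)CO[Si](c3ccccc3)(c3ccccc3)C(C)(C)C)[C@@H]2C([Sn](CCCC)(CCCC)CCCC)O[C@@H](CC(OC)(OC)CCCC=O)[C@H]12
F3 | step 10 | (2E)-4-methylpenta-2,4-dienal | O=C/C=C/C(C)=C
F4 | step 10 | 2-[(1E)-3-methylbuta-1,3-dien-1-yl]-1,3-dithiane | C=C(C)/C=C/C1SCCCS1
F5 | step 10 | dithianyl Diels–Alder adduct (15 with 1,3-dithian-2-yl in place of CH2OTES) | C1=C(C)C[C@@H]([C@@H](C)CO[Si](c2ccccc2)(c2ccccc2)C(C)(C)C)[C@H](C(=O)N2[C@H](Cc3ccccc3)COC2=O)[C@@H]1C4SCCCS4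
F6 | step 10 | dithianyl acid (F5 with CO2H in place of the acyl oxazolidinone) | C1=C(C)C[C@@H]([C@@H](C)CO[Si](c2ccccc2)(c2ccccc2)C(C)(C)C)[C@H](C(=O)O)[C@@H]1C4SCCCS4
F7 | step 13 | 4-nitrobenzoate of 21 (C1 ester cis to C16) | O=C(O[C@@H]1[C@H](C)C[C@@H]([C@@H](C)CO[Si](c3ccccc3)(c3ccccc3)C(C)(C)C)[C@@H]2C(=O)OC(OC)[C@H]12)c5ccc(cc5)[N+](=O)[O-]
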